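The numbers in the tables are calculated from invented constants; scatter was added.

Z was what I wanted at the end of alder, cedar and elm, and Z sits in the middle of a chain: X takes Q to give Z, and Z takes Q again to give G.

in all of them: X 0.050 M

| run | Q | remark | time |
|---|---|---|---|
| north-west | 0.017 M | run made earlier |  |
| north-east | 0.089 M | run made earlier |  |
| alder | 0.0250 M |  | 12 h |
| cedar | 0.0400 M |  | 12 h |
| elm | 0.100 M |  | 12 h |

| run | time / h | Z / % | G / % |
|---|---|---|---|
| north-west | 1.00 | 7.7 | 0 |
| north-west | 2.00 | 13.2 | 1.0 |
| north-west | 3.00 | 17.0 | 0.8 |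
| north-west | 6.00 | 23.4 | 1.9 |
| north-west | 12.0 | 28.1 | 1.6 |
| north-east | 1.00 | 31.1 | 4.5 |
| north-east | 2.00 | 42.4 | 11.2 |
| north-east | 3.00 | 45.8 | 16.6 |
| north-east | 6.00 | 51.2 | 23.1 |
| north-east | 12.0 | 64.7 | 22.3 |

(standard deviation of a reading: 0.3 percentage points)

* how much Z is there at the end, in percent of the X charged: for each flask in turn (alder, cedar, elm)

- the earlier runs were read with a standard deviation of 0.3 percentage points
- a reading or a percentage of G counts all its forms, free or not

I worked in fractions of the X charge: e is the Q charged, x the X left, q the Q left. In the north-west run, G read 1.6 % at 12.0 h, far less than Z at 28.1 %, so I counted Q as going to X. The difference x − q then stays constant, and the reading at 3.00 h gives: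

e = 0.340, q = 0.162, x = 0.822

κ = ln(e·x/q) / ((x − q)·t) = 0.275 h⁻¹

This κ, my clock, is the fraction of X lost per hour at unit x and q. Run forward with g = x − q and r = exp(g·κ·t), it gives q = e·g/(r − e) and x = q + g:

alder: e = 0.500, r = 5.22, x = 0.553

cedar: e = 0.800, r = 1.94, x = 0.341

For the zero of the scale I took the statistical case, a selectivity factor of 2, where the second addition runs at half the speed of the first:

Z = 2(√x − x)

alder: Z = 0.381; cedar: Z = 0.486

I tested this curve on the north-east run. At 6.00 h it gave 50.0 % against a reading of 51.2 %, but at 12.0 h it gave 46.1 % against 64.7 %. For elm I therefore borrowed that last reading.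

The forecast stands at 39 %, 46 % and 65 %, assuming that “G inhibits or sequesters something once it builds up”; its cedar figure is lower than mine.

The flasks gave Z of 38.0 % in alder, 51.3 % in cedar and 63.9 % in elm.

    X + Q → Z (k = 0.00160 M⁻¹ s⁻¹)
    Q + Z ⇌ G (K = 5.30 M⁻¹, k = 8.90 × 10⁻⁴ M⁻¹ s⁻¹)
    X + G ⇌ J, settled at all times (K = 230 M⁻¹)

The link that gave way was my curve, which has no return. In cedar, the run without the way back from G to Q + Z ends at 42.6 % of Z against 51.3 %, so that return is a part of where Z stands. Two more things act together there: without the tying up of X + G as J, cedar ends at 62.5 % of Z, and at 120 h instead of the hour of the reading it stands at 79.3 %. The clock gives cedar a half-life of X, first step alone at the charged Q, of 3.15 h, against 3.0 h in the flask. In alder, the clock left 55.3 % of the X charged, and the flask held 54.7 %.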